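**Plan**

1. Last cut (key event): C3=C4 of the 2,2-dimethyl-2H-chromene (pyran ring fused to ring B) and the C2''=C3'' olefin of the 8-prenyl chain are cut together. This leads back to a 3'-vinyl / 4'-O–C(CH3)2–CH=CH2 pair on ring B and an allyl group on C8 of ring A; one ruthenium carbene makes both olefins.
2. What makes it possible: both isoprenoid units end in an olefin. C3=C4 is a cis styrenyl bond in a six-membered ring next to the quaternary C2 (gem-dimethyl: favourable rotamer, no homodimerisation), the prenyl end is a trisubstituted olefin, and rings A and C carry no metathesis-active bond.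
3. Second cut: C2–C1' between ring C and ring B, giving 8-allyl-7-silyloxychromone and an arylboronic acid (rhodium-catalysed asymmetric 1,4-addition).
4. Fragments: 7-hydroxychromone → O-allyl ether → Claisen to C8 → TIPS ether; 5-bromosalicylaldehyde → tertiary propargyl ether → semi-hydrogenation → Wittig → Br/Li/B exchange.
5. Forward order: rings A and C come as the chromone, ring B is joined at C2, the 7-OH is freed, and the chromene pyran ring closes last, in the same flask in which the prenyl group is completed.
6. Stereochemistry: the only stereocentre, C2 (S), is set by ligand control in the 1,4-addition (aryl to the Re face of chromone C2) and is kept because all later steps are neutral or buffered.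

Key step: step 10

Remark on the chemistry: C2 of the target is S (O1 > aryl > C3 > H); the S antipode of the bisphosphine in step 8 is the one expected from the usual quadrant model to deliver aryl to the Re face of chromone C2, and the R antipode would be taken if a test reaction showed the opposite sense.

**Route**

Step 1
Reactants: 1 7-hydroxy-4H-chromen-4-one
Product: 2 7-(allyloxy)-4H-chromen-4-one
Conditions: allyl bromide, K2CO3, acetone, reflux
Reagents that add atoms: allyl bromide C=CCBr
Why: Williamson ether synthesis; the acidic 7-OH (a vinylogous acid) is alkylated by SN2 on allyl bromide under carbonate conditions that leave the chromone untouched.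

Step 2
Reactants: 2 7-(allyloxy)-4H-chromen-4-one
Product: 3 8-allyl-7-hydroxy-4H-chromen-4-one
Conditions: N,N-diethylaniline, 200 °C, sealed tube
Reagents that add atoms: none
Why: Aromatic Claisen rearrangement ([3,3]-sigmatropic shift, then enolisation); in 7-allyloxybenzopyranones the allyl group should migrate to C8 rather than C6 because the C7–C8 bond has the higher double-bond character.

Step 3
Reactants: 3 8-allyl-7-hydroxy-4H-chromen-4-one
Product: 4 8-allyl-7-[(triisopropylsilyl)oxy]-4H-chromen-4-one
Conditions: TIPSCl, imidazole, DMF, rt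
Reagents that add atoms: triisopropylsilyl chloride CC(C)[Si](Cl)(C(C)C)C(C)C
Why: Imidazole-promoted silylation of the phenol gives a bulky TIPS ether that keeps the 7-oxygen neutral during the rhodium step and can be removed with buffered fluoride, which spares the tertiary allyl aryl ether brought in later.

Step 4
Reactants: 5 5-bromo-2-hydroxybenzaldehyde
Product: 6 5-bromo-2-[(2-methylbut-3-yn-2-yl)oxy]benzaldehyde
Conditions: 3-chloro-3-methylbut-1-yne, DBU, CuCl2·2H2O (1 mol%), MeCN, 0 °C to rt
Reagents that add atoms: 3-chloro-3-methylbut-1-yne C#CC(C)(C)Cl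
Why: Copper-catalysed propargylic etherification (ionisation of the tertiary chloride to a copper-stabilised propargyl cation, then O-alkylation) is the standard way to tertiary aryl propargyl ethers of acidic phenols and runs at 0 °C, far below the onset of the propargyl Claisen rearrangement.

Step 5
Reactants: 6 5-bromo-2-[(2-methylbut-3-yn-2-yl)oxy]benzaldehyde
Product: 7 5-bromo-2-[(2-methylbut-3-en-2-yl)oxy]benzaldehyde
Conditions: H2 (1 atm), Pd/CaCO3 poisoned with Pb(OAc)2 (Lindlar catalyst), quinoline, EtOAc, rt
Reagents that add atoms: none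
Why: Lindlar semi-hydrogenation should stop at the alkene because the poisoned palladium binds the terminal alkyne far more strongly than the product olefin, and it does not reduce the aryl bromide or the aldehyde.

Step 6
Reactants: 7 5-bromo-2-[(2-methylbut-3-en-2-yl)oxy]benzaldehyde
Product: 8 4-bromo-1-[(2-methylbut-3-en-2-yl)oxy]-2-vinylbenzene
Conditions: Ph3PCH3Br, KOtBu, THF, 0 °C to rt
Reagents that add atoms: methyltriphenylphosphonium bromide C[P+](c1ccccc1)(c1ccccc1)c1ccccc1.[Br-]
Why: Wittig methylenation of a non-enolisable aryl aldehyde with the unstabilised ylide; the aryl bromide and the tertiary allyl ether are inert to it.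

Step 7
Reactants: 8 4-bromo-1-[(2-methylbut-3-en-2-yl)oxy]-2-vinylbenzene
Product: 11 {4-[(2-methylbut-3-en-2-yl)oxy]-3-vinylphenyl}boronic acid, via aryllithium 9 (not isolated), via lithium aryltriisopropoxyborate 10 (not isolated)
Conditions: B(OiPr)3, then n-BuLi, THF/toluene, −78 °C; sat. aq. NH4Cl, 0 °C
Reagents that add atoms: triisopropyl borate CC(C)OB(OC(C)C)OC(C)C; water O
Why: Bromine–lithium exchange with in-situ borate trapping; exchange at −78 °C is much faster than addition of butyllithium to the styrene or to the borate, the aryllithium is captured at once as the ate complex, and near-neutral hydrolysis should give the boronic acid without ionising the acid-labile tertiary allyl ether.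

Step 8
Reactants: 4 8-allyl-7-[(triisopropylsilyl)oxy]-4H-chromen-4-one; 11 {4-[(2-methylbut-3-en-2-yl)oxy]-3-vinylphenyl}boronic acid
Product: 12 (S)-8-allyl-2-{4-[(2-methylbut-3-en-2-yl)oxy]-3-vinylphenyl}-7-[(triisopropylsilyl)oxy]chroman-4-one
Conditions: [Rh(OH)(cod)]2 (2.5 mol%), (S)-MeO-F12-BIPHEP (5.5 mol%), toluene/H2O (10:1), 30 °C
Reagents that add atoms: none
Why: Hayashi–Miyaura-type asymmetric 1,4-addition of an arylboronic acid to a chromone (transmetalation to an aryl complex of monovalent rhodium, enantioface-selective insertion of C2=C3, protonolysis of the rhodium enolate by water); the C2-symmetric bisphosphine should block the Si face of C2 so that aryl adds to the Re face and sets 2S, and the electron-poor ligand makes insertion fast enough at 30 °C, without added base, to outrun enolate ring-opening and addition to the isolated olefins.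

Step 9
Reactants: 12 (S)-8-allyl-2-{4-[(2-methylbut-3-en-2-yl)oxy]-3-vinylphenyl}-7-[(triisopropylsilyl)oxy]chroman-4-one
Product: 13 (S)-8-allyl-7-hydroxy-2-{4-[(2-methylbut-3-en-2-yl)oxy]-3-vinylphenyl}chroman-4-one
Conditions: TBAF, AcOH (1:1), THF, 0 °C
Reagents that add atoms: none
Why: Fluoride-induced cleavage of the aryl silyl ether, buffered with acetic acid so that the 7-phenoxide is protonated at once and cannot start a retro-oxa-Michael opening of ring C (which would racemise C2); the tertiary allyl ether and the olefins are inert to fluoride.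

Step 10
Reactants: 13 (S)-8-allyl-7-hydroxy-2-{4-[(2-methylbut-3-en-2-yl)oxy]-3-vinylphenyl}chroman-4-one
Product: 15 (S)-2-(2,2-dimethyl-2H-chromen-6-yl)-7-hydroxy-8-(3-methylbut-2-en-1-yl)chroman-4-one (target), via 8-allyl chromene flavanone 14 (not isolated)
Conditions: RuCl2(=CHPh)(PCy3)(H2IMes) (second-generation Grubbs catalyst, 5 mol%), CH2Cl2 (0.005 M), 40 °C; then 2-methyl-2-butene (large excess), rt, sealed vessel
Reagents that add atoms: 2-methyl-2-butene CC=C(C)C
Why: Olefin metathesis by the Chauvin mechanism: the ruthenium carbene loads on the unhindered 3'-vinyl group, adds across the vinyl group of the neighbouring O–C(CH3)2–CH=CH2 ether to a ruthenacyclobutane, and cycloreversion forms C3=C4 with loss of ethylene; after 2-methyl-2-butene is added the same catalyst turns the C8-allyl terminus into the trisubstituted prenyl olefin with loss of propene. The closest known reaction types are ring-closing metathesis of 2-vinylaryl allyl ethers to 2H-chromenes and cross metathesis of allylarenes with 2-methyl-2-butene to prenylarenes. The one ring closed is the six-membered pyran ring of the chromene, by ring-closing metathesis between two terminal vinyl groups ([2+2] cycloaddition and cycloreversion), which leaves the new double bond endocyclic and cis by ring constraint. No stereocentre is formed, and C2 of the flavanone stays untouched because the medium is neutral and aprotic. The step needs chemoselectivity among three terminal olefins and two product olefins: the gem-dimethyl group favours the reactive rotamer and prevents homodimerisation of that vinyl group, six-membered closure at high dilution is much faster than any intermolecular event, the only other ring closures (the C8-allyl group with an olefin of ring B) would give strained ten- or thirteen-membered cyclophanes, and the cis C3=C4 bond and the trisubstituted prenyl bond are too hindered to re-enter the cycle. Adding 2-methyl-2-butene only after ring closure keeps the styrene end from being capped beforehand as a slower trisubstituted olefin.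

**Compound list**

1 | 7-hydroxy-4H-chromen-4-one | O=c1ccoc2cc(O)ccc12 | starting material
2 | 7-(allyloxy)-4H-chromen-4-one | O=c1ccoc2cc(OCC=C)ccc12 | intermediate
3 | 8-allyl-7-hydroxy-4H-chromen-4-one | O=c1ccoc2c(CC=C)c(O)ccc12 | intermediate
4 | 8-allyl-7-[(triisopropylsilyl)oxy]-4H-chromen-4-one | O=c1ccoc2c(CC=C)c(O[Si](C(C)C)(C(C)C)C(C)C)ccc12 | intermediate
5 | 5-bromo-2-hydroxybenzaldehyde | O=Cc1cc(Br)ccc1O | starting material
6 | 5-bromo-2-[(2-methylbut-3-yn-2-yl)oxy]benzaldehyde | O=Cc1cc(Br)ccc1OC(C)(C)C#C | intermediate
7 | 5-bromo-2-[(2-methylbut-3-en-2-yl)oxy]benzaldehyde | O=Cc1cc(Br)ccc1OC(C)(C)C=C | intermediate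
8 | 4-bromo-1-[(2-methylbut-3-en-2-yl)oxy]-2-vinylbenzene | C=Cc1cc(Br)ccc1OC(C)(C)C=C | intermediate
9 | {4-[(2-methylbut-3-en-2-yl)oxy]-3-vinylphenyl}lithium (not isolated) | [Li]c1ccc(OC(C)(C)C=C)c(C=C)c1 | intermediate
10 | lithium triisopropoxy{4-[(2-methylbut-3-en-2-yl)oxy]-3-vinylphenyl}borate (not isolated) | CC(C)O[B-](OC(C)C)(OC(C)C)c1ccc(OC(C)(C)C=C)c(C=C)c1.[Li+] | intermediate
11 | {4-[(2-methylbut-3-en-2-yl)oxy]-3-vinylphenyl}boronic acid | OB(O)c1ccc(OC(C)(C)C=C)c(C=C)c1 | intermediate
12 | (S)-8-allyl-2-{4-[(2-methylbut-3-en-2-yl)oxy]-3-vinylphenyl}-7-[(triisopropylsilyl)oxy]chroman-4-one | C=CCc1c(O[Si](C(C)C)(C(C)C)C(C)C)ccc2c1O[C@H](c1ccc(OC(C)(C)C=C)c(C=C)c1)CC2=O | intermediate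
13 | (S)-8-allyl-7-hydroxy-2-{4-[(2-methylbut-3-en-2-yl)oxy]-3-vinylphenyl}chroman-4-one | C=CCc1c(O)ccc2c1O[C@H](c1ccc(OC(C)(C)C=C)c(C=C)c1)CC2=O | intermediate
14 | (S)-8-allyl-2-(2,2-dimethyl-2H-chromen-6-yl)-7-hydroxychroman-4-one (not isolated) | C=CCc1c(O)ccc2c1O[C@H](c1ccc3c(c1)C=CC(C)(C)O3)CC2=O | intermediate
15 | (S)-2-(2,2-dimethyl-2H-chromen-6-yl)-7-hydroxy-8-(3-methylbut-2-en-1-yl)chroman-4-one | CC(C)=CCc1c(O)ccc2c1O[C@H](c1ccc3c(c1)C=CC(C)(C)O3)CC2=O | target

**Step count and risks**

Total step count: 10. Longest linear sequence: 7 steps (5 → 15 through steps 4, 5, 6, 7, 8, 9 and 10).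

Steps most likely to fail:

Step 8. Insertion into the electron-rich silyloxy chromone may be slow, so that protodeboronation of the electron-rich boronic acid, insertion of aryl–rhodium into the styrene unit, or β-oxygen elimination of the rhodium enolate (ring opening with loss of enantiomeric purity) compete. The fallback replaces asymmetric catalysis by a chalcone route with resolution; it sets out from 3 and 8 and comes back at 13. Alkaline ring opening of chromone 3 (2 M aq. NaOH, 80 °C, then dilute acid) should give 1-(3-allyl-2,4-dihydroxyphenyl)ethan-1-one F1 with loss of formate. Bromide 8 is formylated (n-BuLi, THF, −78 °C, then DMF) to 4-[(2-methylbut-3-en-2-yl)oxy]-3-vinylbenzaldehyde F2. Claisen–Schmidt condensation of F1 with F2 (KOH, EtOH/H2O, rt) should give (E)-1-(3-allyl-2,4-dihydroxyphenyl)-3-{4-[(2-methylbut-3-en-2-yl)oxy]-3-vinylphenyl}prop-2-en-1-one F3. NaOAc in refluxing EtOH closes ring C by oxa-Michael addition to the racemic flavanone, and preparative chromatography on a chiral stationary phase separates 13 from (R)-8-allyl-7-hydroxy-2-{4-[(2-methylbut-3-en-2-yl)oxy]-3-vinylphenyl}chroman-4-one F4, which can be returned to the chalcone equilibrium.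

Step 10. Ruthenium hydride species may shift the C8-allyl double bond into conjugation next to the free phenol before cross metathesis (leading to a chain one carbon short), or cross metathesis may stall after the ring has closed. The fallback separates the two metathesis events and installs the prenyl group on the simple, silyl-protected fragment; it sets out from 4 and comes back at 15. Cross metathesis of 4 with 2-methyl-2-butene (same ruthenium catalyst, CH2Cl2, rt) should give 8-(3-methylbut-2-en-1-yl)-7-[(triisopropylsilyl)oxy]-4H-chromen-4-one F5. Rhodium-catalysed addition of 11 as in step 8 gives (S)-8-(3-methylbut-2-en-1-yl)-2-{4-[(2-methylbut-3-en-2-yl)oxy]-3-vinylphenyl}-7-[(triisopropylsilyl)oxy]chroman-4-one F6. Buffered TBAF as in step 9 gives (S)-7-hydroxy-8-(3-methylbut-2-en-1-yl)-2-{4-[(2-methylbut-3-en-2-yl)oxy]-3-vinylphenyl}chroman-4-one F7. Ring-closing metathesis alone (no 2-methyl-2-butene, high dilution) then closes the chromene to 15.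

Step 4. The tertiary propargyl chloride may eliminate to the enyne, and O-alkylation of the hydrogen-bonded ortho-formyl phenol may be sluggish. The fallback makes the tertiary allyl ether directly by allylic substitution; it sets out from 5 and comes back at 7, without passing through 6. tert-Butyl (2-methylbut-3-en-2-yl) carbonate F8 (from 2-methylbut-3-en-2-ol and Boc2O) reacts with 5 under Pd(PPh3)4 (zerovalent palladium) in THF at 0 °C in a decarboxylative Tsuji–Trost etherification. This should give the branched ether 7 under kinetic control.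

**Further compounds**

F1 | step 8 | 1-(3-allyl-2,4-dihydroxyphenyl)ethan-1-one | CC(=O)c1ccc(O)c(CC=C)c1O
F2 | step 8 | 4-[(2-methylbut-3-en-2-yl)oxy]-3-vinylbenzaldehyde | O=Cc1ccc(OC(C)(C)C=C)c(C=C)c1
F3 | step 8 | (E)-1-(3-allyl-2,4-dihydroxyphenyl)-3-{4-[(2-methylbut-3-en-2-yl)oxy]-3-vinylphenyl}prop-2-en-1-one | C=CCc1c(O)ccc(C(=O)/C=C/c2ccc(OC(C)(C)C=C)c(C=C)c2)c1O
F4 | step 8 | (R)-8-allyl-7-hydroxy-2-{4-[(2-methylbut-3-en-2-yl)oxy]-3-vinylphenyl}chroman-4-one | C=CCc1c(O)ccc2c1O[C@@H](c1ccc(OC(C)(C)C=C)c(C=C)c1)CC2=O
F5 | step 10 | 8-(3-methylbut-2-en-1-yl)-7-[(triisopropylsilyl)oxy]-4H-chromen-4-one | O=c1ccoc2c(CC=C(C)C)c(O[Si](C(C)C)(C(C)C)C(C)C)ccc12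
F6 | step 10 | (S)-8-(3-methylbut-2-en-1-yl)-2-{4-[(2-methylbut-3-en-2-yl)oxy]-3-vinylphenyl}-7-[(triisopropylsilyl)oxy]chroman-4-one | CC(C)=CCc1c(O[Si](C(C)C)(C(C)C)C(C)C)ccc2c1O[C@H](c1ccc(OC(C)(C)C=C)c(C=C)c1)CC2=O
F7 | step 10 | (S)-7-hydroxy-8-(3-methylbut-2-en-1-yl)-2-{4-[(2-methylbut-3-en-2-yl)oxy]-3-vinylphenyl}chroman-4-one | CC(C)=CCc1c(O)ccc2c1O[C@H](c1ccc(OC(C)(C)C=C)c(C=C)c1)CC2=O
F8 | step 4 | tert-butyl (2-methylbut-3-en-2-yl) carbonate | CC(C)(C)OC(=O)OC(C)(C)C=C
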